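All runs are calculated from invented constants.

The vessel holds L and takes in E by steady feed; the aim is the height and time of the top of Q.

common to all: E 1.4 M (fed, over 3.0 min)
- Saturday's: L 1.33 M; the very flask that is asked about, followed so far; the fed solution adds 1.0 times the starting volume
- Tuesday's: L 2.7 M; run made earlier; the fed solution adds 1.0 times the starting volume
- flask: L 1.33 M; the fed solution adds 1.0 times the starting volume; time 3.0 h

| run | time / min | Q / % | E / % |
|---|---|---|---|
| Saturday's | 1.00 | 3.0 | 30.3 |
| Saturday's | 3.00 | 15.5 | 78.3 |
| Saturday's | 5.00 | 22.8 | 59.0 |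
| Saturday's | 8.00 | 26.2 | 40.1 |
| Saturday's | 12.0 | 27.0 | 23.6 |
| Saturday's | 15.0 | 26.4 | 16.9 |
| Tuesday's | 20.0 | 47.4 | 0.2 |
| Tuesday's | 40.0 | 45.4 | 0 |
| Tuesday's | 60.0 | 43.3 | 0.1 |
| Tuesday's | 80.0 | 40.9 | 0 |
| Tuesday's | 120 | 37.1 | 0 |

(each reading ± 0.3 percentage points)

- percent here means E units held: one X counts as two
- amounts are per litre of the starting volume; all of the dose is in the solution fed
- the numbers in the tables scatter by 0.3 percentage points (one standard deviation)
- on the list of suspects stand: L + Q -> G; L + G -> D; E + L -> Q; E + Q -> X
- percentages count the whole charge, also what has not yet gone in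

- time, not beyond 3.0 h, at which the flask holds most Q
- the amount of Q, in percent of the E charged, at that time

Q is made by E + L and lost by E + Q to X, while L + Q to G is treated as a correction. Dividing the net rate of Q by the rate at which E + L and Q's making use L cancels c(E), the feed and the volume: per L used, Q gains one less S·c(Q)/c(L), where S, the selectivity factor, is the E + Q constant over the E + L constant.

In the flask, Q starts low, 3.0% at 1.00 min. E reaches its reading of 78.3% at the end of the feed, and Q then bends over towards the point where c(L)/c(Q) equals S. The highest reading, 27.0%, stands at 12.0 min. Counting one L for each Q and each X, with X holding two E units, leaves 0.606 M of L per starting volume, so S reads 1.60.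

Integrating from a flask without Q, with L + Q to G left aside, gives the peak share, the most Q per L charged while E lasts, S^(S/(1−S)), which reads 0.285. The reckoned top of the flask, before that correction, is therefore 27.1% of the E charged.

Tuesday's tail, with E read at 0%, falls at 0.00245 min⁻¹ with c(L) near 0.848 M. Scaled by c(L) and held over the climb at the top's values, this rate takes an estimated 0.28 percentage points, far less than the top. My reckoning is thus 26.8% near 12.0 min, with Q falling afterwards.

The forecast stood slightly higher, at 27.1% and 0.19 h: “Expect about 27% at roughly 11.5 min.”

The flask gives 26.8% at 0.191 h.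

    L + Q → G (k = 0.00360 L mol⁻¹ min⁻¹)
    L + G → D (k = 0.160 L mol⁻¹ min⁻¹)
    E + L → Q (k = 0.200 L mol⁻¹ min⁻¹)
    E + Q → X (k = 0.320 L mol⁻¹ min⁻¹)

At 0.0820 h in the flask, L goes into Q 150 times as fast as into G, and at the best time G stands at 0.252% and D at 0.0829%. The top of the flask is 0.282 of Q per L charged, against the peak share of 0.285. For the neighbour flask with 0.80 M of L the peak share gives 16.3%, and the top of that flask stands at 16.2%.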